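**Retrosynthetic overview**
1. Target 26 ⇐ desilylation ⇐ peripheral epoxidation of the 1(10)-E alkene ⇐ Mitsunobu esterification at C8 with inversion ⇐ macrocyclic alcohol 22.
2. Key disconnection C7–C8: intramolecular Cr(II) Barbier reaction of the ω-formyl 3-(bromomethyl)butenolide 20. The 2-acylallyl chromium turns the lactone β-carbon (normally an acceptor) into a nucleophile toward the C8 aldehyde; this closes the ten-membered ring and creates C7, C8 and the 11(13)-methylene.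
3. 20 ⇐ lactol 11 + β-iodoacrylate 14 (Ni/Cr coupling–lactonisation builds the C6–O butenolide and sets C6).
4. 11 ⇐ butenolide 10 (temporary ring locking the 4Z alkene) ⇐ aldehyde 6 + methyl propiolate (asymmetric alkynylation sets C3; syn-methylcupration) ⇐ alkyne 1 + oxirane (carboalumination sets 1(10)E).
5. Ring order: temporary C3–O butenolide → permanent C6–O butenolide → ten-membered carbocycle → epoxide.

Assumption: the SMILES encodes the (1R,3R,6R,7R,8R,10R)-4Z heliangolide (germacrane numbering, lactone C12 on O6); where a chiral ligand is named, its antipode is used if the sense of induction proves opposite.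

**Step 1**
Reactants: 1 tert-butyl(but-3-yn-1-yloxy)dimethylsilane; 2 oxirane
Product: 5 (E)-6-[(tert-butyldimethylsilyl)oxy]-4-methylhex-3-en-1-ol, via E-vinylalane 3 (not isolated), via lithium alanate 4 (not isolated)
Conditions: Me3Al, Cp2ZrCl2 (25 mol %), CH2Cl2, 0 °C → rt; n-BuLi, hexane/THF, −78 → 0 °C; then 2, −30 °C → rt; aq. work-up
Reagents that add atoms: trimethylaluminium, C[Al](C)C
Why: Negishi Zr-catalysed syn-carboalumination puts Me on C10 and Al on C1, and the derived alanate opens oxirane with retention, fixing the 1(10)-E alkene (no stereocentre formed).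

**Step 2**
Reactants: 5 (E)-6-[(tert-butyldimethylsilyl)oxy]-4-methylhex-3-en-1-ol
Product: 6 (E)-6-[(tert-butyldimethylsilyl)oxy]-4-methylhex-3-enal
Conditions: Dess–Martin periodinane, CH2Cl2, 0 °C; used crude
Reagents that add atoms: none
Why: Dess–Martin oxidation is non-basic, so the β,γ-unsaturated aldehyde is obtained without conjugation.

**Step 3**
Reactants: 6 (E)-6-[(tert-butyldimethylsilyl)oxy]-4-methylhex-3-enal; 7 methyl propiolate
Product: 8 methyl (4R,6E)-9-[(tert-butyldimethylsilyl)oxy]-4-hydroxy-7-methylnon-6-en-2-ynoate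
Conditions: (S,S)-ProPhenol (20 mol %), Me2Zn, Ph3P=O (40 mol %), toluene, 4 °C
Reagents that add atoms: none
Why: Zn–ProPhenol catalytic asymmetric alkynylation; the dinuclear zinc catalyst delivers the zinc propiolate to the Si face of the aldehyde and sets C3 (R) under catalyst control.

**Step 4**
Reactants: 8 methyl (4R,6E)-9-[(tert-butyldimethylsilyl)oxy]-4-hydroxy-7-methylnon-6-en-2-ynoate
Product: 10 (5R)-5-[(2E)-5-[(tert-butyldimethylsilyl)oxy]-3-methylpent-2-en-1-yl]-4-methylfuran-2(5H)-one, via Z-hydroxy enoate 9 (not isolated)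
Conditions: Me2CuLi (from CuI, MeLi; 3 equiv), THF, −78 °C; aq. NH4Cl, warm to rt
Reagents that add atoms: lithium dimethylcuprate, [Li+].C[Cu-]C
Why: syn-carbocupration of the ynoate (Me to C4, Cu to C5) and protonation with retention give the Z-enoate, whose cis ester lactonises onto the C3 hydroxyl (cuprate/γ-hydroxy-ynoate butenolide synthesis); the 4Z geometry is locked in the ring and C3 is untouched.

**Step 5**
Reactants: 10 (5R)-5-[(2E)-5-[(tert-butyldimethylsilyl)oxy]-3-methylpent-2-en-1-yl]-4-methylfuran-2(5H)-one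
Product: 11 (5R)-5-[(2E)-5-[(tert-butyldimethylsilyl)oxy]-3-methylpent-2-en-1-yl]-4-methyl-2,5-dihydrofuran-2-ol (anomers)
Conditions: DIBAL-H (1.1 equiv), CH2Cl2, −78 °C; Rochelle salt
Reagents that add atoms: none
Why: DIBAL half-reduction of a lactone stops at the aluminium acetal at −78 °C, giving the lactol as a Z-locked γ-hydroxy-enal equivalent.

**Step 6**
Reactants: 7 methyl propiolate; 12 formaldehyde (from cracked paraformaldehyde)
Product: 14 methyl (2Z)-2-(hydroxymethyl)-3-iodoprop-2-enoate, via iodomagnesium allenolate 13 (not isolated)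
Conditions: MgI2, CH2Cl2, 0 °C → rt
Reagents that add atoms: magnesium iodide, [Mg+2].[I-].[I-]
Why: iodo-Morita–Baylis–Hillman (halo-aldol) reaction, here with formaldehyde as the aldehyde: iodide adds to the propiolate and the β-iodoallenolate is hydroxymethylated at Cα, the kinetic product having I cis to the ester (Z).

**Step 7**
Reactants: 11 (5R)-5-[(2E)-5-[(tert-butyldimethylsilyl)oxy]-3-methylpent-2-en-1-yl]-4-methyl-2,5-dihydrofuran-2-ol; 14 methyl (2Z)-2-(hydroxymethyl)-3-iodoprop-2-enoate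
Product: 16 (5R)-3-(hydroxymethyl)-5-[(1Z,3R,5E)-8-[(tert-butyldimethylsilyl)oxy]-3-hydroxy-2,6-dimethylocta-1,5-dien-1-yl]furan-2(5H)-one, via open-chain hydroxy ester 15 (not isolated)
Conditions: CrCl2, NiCl2 (cat.), Kishi (S)-sulfonamide–oxazoline ligand, Et3N, THF, rt
Reagents that add atoms: none
Why: Nozaki–Hiyama–Kishi coupling: the Z-β-iodoacrylate becomes a vinyl–Cr(III) species that adds to the open hydroxy-enal form of the lactol, and the chromium alkoxide lactonises onto the cis ester; the chiral ligand on Cr directs Si-face attack to set C6 (R), and the C6 epimer is a separable diastereomer.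

**Step 8**
Reactants: 16 (5R)-3-(hydroxymethyl)-5-[(1Z,3R,5E)-8-[(tert-butyldimethylsilyl)oxy]-3-hydroxy-2,6-dimethylocta-1,5-dien-1-yl]furan-2(5H)-one
Product: 17 (5R)-3-(bromomethyl)-5-[(1Z,3R,5E)-8-[(tert-butyldimethylsilyl)oxy]-3-hydroxy-2,6-dimethylocta-1,5-dien-1-yl]furan-2(5H)-one
Conditions: CBr4 (1.05 equiv), PPh3, CH2Cl2, −20 °C
Reagents that add atoms: carbon tetrabromide, BrC(Br)(Br)Br
Why: Appel bromination is much faster at the unhindered primary allylic hydroxyl than at the secondary C3 hydroxyl at low temperature.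

**Step 9**
Reactants: 17 (5R)-3-(bromomethyl)-5-[(1Z,3R,5E)-8-[(tert-butyldimethylsilyl)oxy]-3-hydroxy-2,6-dimethylocta-1,5-dien-1-yl]furan-2(5H)-one
Product: 18 (5R)-3-(bromomethyl)-5-[(1Z,3R,5E)-3,8-bis[(tert-butyldimethylsilyl)oxy]-2,6-dimethylocta-1,5-dien-1-yl]furan-2(5H)-one
Conditions: TBSOTf, 2,6-lutidine, CH2Cl2, −78 °C
Reagents that add atoms: tert-butyldimethylsilyl triflate, CC(C)(C)[Si](C)(C)OS(=O)(=O)C(F)(F)F
Why: silyl triflate with a hindered, non-nucleophilic base silylates the C3 alcohol without touching the allylic bromide or enolising the butenolide at −78 °C.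

**Step 10**
Reactants: 18 (5R)-3-(bromomethyl)-5-[(1Z,3R,5E)-3,8-bis[(tert-butyldimethylsilyl)oxy]-2,6-dimethylocta-1,5-dien-1-yl]furan-2(5H)-one
Product: 19 (5R)-3-(bromomethyl)-5-[(1Z,3R,5E)-3-[(tert-butyldimethylsilyl)oxy]-8-hydroxy-2,6-dimethylocta-1,5-dien-1-yl]furan-2(5H)-one
Conditions: CSA (10 mol %), MeOH/CH2Cl2, 0 °C
Reagents that add atoms: none
Why: acid-catalysed methanolysis removes a primary TBS ether far faster than a secondary one.

**Step 11**
Reactants: 19 (5R)-3-(bromomethyl)-5-[(1Z,3R,5E)-3-[(tert-butyldimethylsilyl)oxy]-8-hydroxy-2,6-dimethylocta-1,5-dien-1-yl]furan-2(5H)-one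
Product: 20 (5R)-3-(bromomethyl)-5-[(1Z,3R,5E)-3-[(tert-butyldimethylsilyl)oxy]-2,6-dimethyl-8-oxoocta-1,5-dien-1-yl]furan-2(5H)-one
Conditions: Dess–Martin periodinane, CH2Cl2, 0 °C; used at once
Reagents that add atoms: none
Why: Dess–Martin oxidation gives the β,γ-unsaturated aldehyde without base, so neither the aldehyde nor the base-sensitive butenolide isomerises.

**Step 12**
Reactants: 20 (5R)-3-(bromomethyl)-5-[(1Z,3R,5E)-3-[(tert-butyldimethylsilyl)oxy]-2,6-dimethyl-8-oxoocta-1,5-dien-1-yl]furan-2(5H)-one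
Product: 22 (3R,6R,7R,8S)-3-[(tert-butyldimethylsilyl)oxy]-8-hydroxygermacra-1(10)E,4Z,11(13)-trien-12,6-olide, via allylchromium(III) species 21 (not isolated)
Conditions: CrCl2 (6 equiv), THF, rt, syringe-pump addition, 2 mM
Reagents that add atoms: none
Why: Proposed new method: Cr(II) inserts into the allylic C–Br bond to give a 2-acylallyl chromium that attacks the tethered aldehyde through C7 (SE2′, unveiling the exo-methylene) in a six-membered chair transition state; the ring-locked E-crotyl-like geometry with C6 and C9 both pseudo-equatorial and approach anti to the C6–C5 bond should give the 6,7-trans lactone and the 7,8-anti (8S) alcohol; closest known reactions are the intermolecular Cr/Zn/In Barbier addition of 3-(bromomethyl)furan-2(5H)-ones to aldehydes and the Nozaki–Hiyama macrocyclisation of ω-formyl allylic bromides to ten-membered germacranolides.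

**Step 13**
Reactants: 22 (3R,6R,7R,8S)-3-[(tert-butyldimethylsilyl)oxy]-8-hydroxygermacra-1(10)E,4Z,11(13)-trien-12,6-olide; 23 3-methylbutanoic acid
Product: 24 (3R,6R,7R,8R)-3-[(tert-butyldimethylsilyl)oxy]-8-(3-methylbutanoyloxy)germacra-1(10)E,4Z,11(13)-trien-12,6-olide
Conditions: PPh3, DIAD, toluene, 0 °C → rt
Reagents that add atoms: none
Why: Mitsunobu esterification proceeds by SN2 displacement of the alkoxyphosphonium, inverting C8 from S to the required R while installing the isovalerate in the same step.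

**Step 14**
Reactants: 24 (3R,6R,7R,8R)-3-[(tert-butyldimethylsilyl)oxy]-8-(3-methylbutanoyloxy)germacra-1(10)E,4Z,11(13)-trien-12,6-olide
Product: 25 (1R,3R,6R,7R,8R,10R)-3-[(tert-butyldimethylsilyl)oxy]-1,10-epoxy-8-(3-methylbutanoyloxy)germacra-4Z,11(13)-dien-12,6-olide
Conditions: mCPBA, NaHCO3, CH2Cl2, −20 → 0 °C
Reagents that add atoms: 3-chloroperoxybenzoic acid, O=C(OO)c1cccc(Cl)c1
Why: Prilezhaev epoxidation selects the most electron-rich 1(10) alkene (C4=C5 is deactivated by two allylic C–O bonds and no longer OH-directed, C11=C13 is conjugated), and peripheral attack on the outer face of the E-alkene in the ten-membered ring is expected to give the natural 1β,10α (1R,10R) trans-epoxide.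

**Step 15**
Reactants: 25 (1R,3R,6R,7R,8R,10R)-3-[(tert-butyldimethylsilyl)oxy]-1,10-epoxy-8-(3-methylbutanoyloxy)germacra-4Z,11(13)-dien-12,6-olide
Product: 26 (1R,3R,6R,7R,8R,10R)-1,10-epoxy-3-hydroxy-8-(3-methylbutanoyloxy)germacra-4Z,11(13)-dien-12,6-olide (CNP0300193.1)
Conditions: HF·pyridine, excess pyridine, THF, 0 °C → rt
Reagents that add atoms: none
Why: pyridine-buffered HF cleaves the secondary silyl ether without opening the epoxide or touching the ester and α-methylene lactone.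

**Compound list**
1 | tert-butyl(but-3-yn-1-yloxy)dimethylsilane | C#CCCO[Si](C)(C)C(C)(C)C | starting material
2 | oxirane | C1CO1 | starting material
3 | (E)-[4-[(tert-butyldimethylsilyl)oxy]-2-methylbut-1-en-1-yl]dimethylalane (not isolated) | C[Al](C)/C=C(\C)CCO[Si](C)(C)C(C)(C)C | intermediate
4 | lithium butyl[(E)-4-[(tert-butyldimethylsilyl)oxy]-2-methylbut-1-en-1-yl]dimethylaluminate (not isolated) | [Li+].CCCC[Al-](C)(C)/C=C(\C)CCO[Si](C)(C)C(C)(C)C | intermediate
5 | (E)-6-[(tert-butyldimethylsilyl)oxy]-4-methylhex-3-en-1-ol | OCC/C=C(\C)CCO[Si](C)(C)C(C)(C)C | intermediate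
6 | (E)-6-[(tert-butyldimethylsilyl)oxy]-4-methylhex-3-enal | O=CC/C=C(\C)CCO[Si](C)(C)C(C)(C)C | intermediate
7 | methyl propiolate | C#CC(=O)OC | starting material
8 | methyl (4R,6E)-9-[(tert-butyldimethylsilyl)oxy]-4-hydroxy-7-methylnon-6-en-2-ynoate | COC(=O)C#C[C@H](O)C/C=C(\C)CCO[Si](C)(C)C(C)(C)C | intermediate
9 | methyl (2Z,4R,6E)-9-[(tert-butyldimethylsilyl)oxy]-4-hydroxy-3,7-dimethylnona-2,6-dienoate (not isolated) | COC(=O)/C=C(/C)[C@H](O)C/C=C(\C)CCO[Si](C)(C)C(C)(C)C | intermediate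
10 | (5R)-5-[(2E)-5-[(tert-butyldimethylsilyl)oxy]-3-methylpent-2-en-1-yl]-4-methylfuran-2(5H)-one | CC1=CC(=O)O[C@@H]1C/C=C(\C)CCO[Si](C)(C)C(C)(C)C | intermediate
11 | (5R)-5-[(2E)-5-[(tert-butyldimethylsilyl)oxy]-3-methylpent-2-en-1-yl]-4-methyl-2,5-dihydrofuran-2-ol (anomers) | CC1=CC(O)O[C@@H]1C/C=C(\C)CCO[Si](C)(C)C(C)(C)C | intermediate
12 | formaldehyde (from paraformaldehyde) | C=O | starting material
13 | iodomagnesium 3-iodo-1-methoxypropa-1,2-dien-1-olate (not isolated) | COC(O[Mg]I)=C=CI | intermediate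
14 | methyl (2Z)-2-(hydroxymethyl)-3-iodoprop-2-enoate | COC(=O)/C(CO)=C\I | intermediate
15 | methyl (2Z,4R,5Z,7R,9E)-12-[(tert-butyldimethylsilyl)oxy]-4,7-dihydroxy-2-(hydroxymethyl)-6,10-dimethyldodeca-2,5,9-trienoate (not isolated) | COC(=O)/C(CO)=C\[C@H](O)/C=C(/C)[C@H](O)C/C=C(\C)CCO[Si](C)(C)C(C)(C)C | intermediate
16 | (5R)-3-(hydroxymethyl)-5-[(1Z,3R,5E)-8-[(tert-butyldimethylsilyl)oxy]-3-hydroxy-2,6-dimethylocta-1,5-dien-1-yl]furan-2(5H)-one | O=C1O[C@@H](C=C1CO)/C=C(/C)[C@H](O)C/C=C(\C)CCO[Si](C)(C)C(C)(C)C | intermediate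
17 | (5R)-3-(bromomethyl)-5-[(1Z,3R,5E)-8-[(tert-butyldimethylsilyl)oxy]-3-hydroxy-2,6-dimethylocta-1,5-dien-1-yl]furan-2(5H)-one | O=C1O[C@@H](C=C1CBr)/C=C(/C)[C@H](O)C/C=C(\C)CCO[Si](C)(C)C(C)(C)C | intermediate
18 | (5R)-3-(bromomethyl)-5-[(1Z,3R,5E)-3,8-bis[(tert-butyldimethylsilyl)oxy]-2,6-dimethylocta-1,5-dien-1-yl]furan-2(5H)-one | O=C1O[C@@H](C=C1CBr)/C=C(/C)[C@H](O[Si](C)(C)C(C)(C)C)C/C=C(\C)CCO[Si](C)(C)C(C)(C)C | intermediate
19 | (5R)-3-(bromomethyl)-5-[(1Z,3R,5E)-3-[(tert-butyldimethylsilyl)oxy]-8-hydroxy-2,6-dimethylocta-1,5-dien-1-yl]furan-2(5H)-one | O=C1O[C@@H](C=C1CBr)/C=C(/C)[C@H](O[Si](C)(C)C(C)(C)C)C/C=C(\C)CCO | intermediate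
20 | (5R)-3-(bromomethyl)-5-[(1Z,3R,5E)-3-[(tert-butyldimethylsilyl)oxy]-2,6-dimethyl-8-oxoocta-1,5-dien-1-yl]furan-2(5H)-one | O=C1O[C@@H](C=C1CBr)/C=C(/C)[C@H](O[Si](C)(C)C(C)(C)C)C/C=C(\C)CC=O | intermediate
21 | dichloro[[(5R)-5-[(1Z,3R,5E)-3-[(tert-butyldimethylsilyl)oxy]-2,6-dimethyl-8-oxoocta-1,5-dien-1-yl]-2-oxo-2,5-dihydrofuran-3-yl]methyl]chromium(III) (not isolated) | O=C1O[C@@H](C=C1C[Cr](Cl)Cl)/C=C(/C)[C@H](O[Si](C)(C)C(C)(C)C)C/C=C(\C)CC=O | intermediate
22 | (3R,6R,7R,8S)-3-[(tert-butyldimethylsilyl)oxy]-8-hydroxygermacra-1(10)E,4Z,11(13)-trien-12,6-olide | C=C1C(=O)O[C@@H]2/C=C(/C)[C@H](O[Si](C)(C)C(C)(C)C)C/C=C(\C)C[C@H](O)[C@@H]12 | intermediate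
23 | 3-methylbutanoic acid (isovaleric acid) | CC(C)CC(=O)O | starting material
24 | (3R,6R,7R,8R)-3-[(tert-butyldimethylsilyl)oxy]-8-(3-methylbutanoyloxy)germacra-1(10)E,4Z,11(13)-trien-12,6-olide | C=C1C(=O)O[C@@H]2/C=C(/C)[C@H](O[Si](C)(C)C(C)(C)C)C/C=C(\C)C[C@@H](OC(=O)CC(C)C)[C@@H]12 | intermediate
25 | (1R,3R,6R,7R,8R,10R)-3-[(tert-butyldimethylsilyl)oxy]-1,10-epoxy-8-(3-methylbutanoyloxy)germacra-4Z,11(13)-dien-12,6-olide | C=C1C(=O)O[C@@H]2/C=C(/C)[C@H](O[Si](C)(C)C(C)(C)C)C[C@H]3O[C@]3(C)C[C@@H](OC(=O)CC(C)C)[C@@H]12 | intermediate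
26 | (1R,3R,6R,7R,8R,10R)-1,10-epoxy-3-hydroxy-8-(3-methylbutanoyloxy)germacra-4Z,11(13)-dien-12,6-olide (CNP0300193.1) | C=C1C(=O)O[C@@H]2/C=C(/C)[C@H](O)C[C@H]3O[C@]3(C)C[C@@H](OC(=O)CC(C)C)[C@@H]12 | target

**Step count**
Total: 15 steps. Longest linear sequence: 14 steps (1 → 26 through steps 1–5 and 7–15; step 6 makes reagent 14).

**Three steps most likely to fail**

Step 12 (ring closure). The ten-membered ring may close slowly against intermolecular coupling or simple reduction of the bromide, and the 6,7-trans/7,8-anti outcome is predicted, not precedented. Fallback, setting out from 19 and coming back at 22: reverse the roles of the two carbons and close the same bond by radical chemistry. Displacing the bromide of 19 with KOAc in DMF gives the allylic acetate alcohol F1. Dess–Martin oxidation of F1 gives the acetoxy aldehyde F2. Treating F2 with SmI2/HMPA in THF at high dilution generates the C8 ketyl, which adds to C7 of the butenolide; the samarium enolate then expels acetate to unveil the exo-methylene, giving 22.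

Step 7 (second butenolide). The lactol may dehydrate to a furan or open poorly, reagent 14 is uncommon, and C6 rests on ligand control against a possibly mismatched chelate. Fallback, setting out from 8 and coming back at 18: keep C3 as an open-chain silyl ether and set C6 by alkynylation instead. TBSOTf/2,6-lutidine on 8 gives the silyl ether ynoate F3. Me2CuLi at −78 °C gives the Z-enoate F4. DIBAL-H gives the Z-allylic alcohol F5, and MnO2 gives the Z-enal F6. Zn–ProPhenol alkynylation of F6 with 7 gives the propargylic alcohol F7. Syn-1,4-hydroalumination of the ynoate of F7 (DIBAL-H/NMO), trapping of the α-alumino acrylate with formaldehyde and lactonisation give the hydroxymethyl butenolide F8. Appel bromination of F8 gives 18.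

Step 13 (Mitsunobu). Inversion at a hindered ring carbinol next to the allylic C7–H may give elimination or retention. Fallback, setting out from 22 and coming back at 24: invert by oxidation and reduction. Dess–Martin oxidation of 22 gives the C8 ketone F9. Reduction of F9 from the outer face (NaBH4/CeCl3, −78 °C, or a CBS catalyst if substrate control is poor) gives the 8R alcohol F10. Acylation of F10 with isovaleric anhydride/DMAP gives 24.

**Further compounds**
F1 | step 12 | (5R)-3-(acetoxymethyl)-5-[(1Z,3R,5E)-3-[(tert-butyldimethylsilyl)oxy]-8-hydroxy-2,6-dimethylocta-1,5-dien-1-yl]furan-2(5H)-one | O=C1O[C@@H](C=C1COC(C)=O)/C=C(/C)[C@H](O[Si](C)(C)C(C)(C)C)C/C=C(\C)CCO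
F2 | step 12 | (5R)-3-(acetoxymethyl)-5-[(1Z,3R,5E)-3-[(tert-butyldimethylsilyl)oxy]-2,6-dimethyl-8-oxoocta-1,5-dien-1-yl]furan-2(5H)-one | O=C1O[C@@H](C=C1COC(C)=O)/C=C(/C)[C@H](O[Si](C)(C)C(C)(C)C)C/C=C(\C)CC=O
F3 | step 7 | methyl (4R,6E)-4,9-bis[(tert-butyldimethylsilyl)oxy]-7-methylnon-6-en-2-ynoate | COC(=O)C#C[C@H](O[Si](C)(C)C(C)(C)C)C/C=C(\C)CCO[Si](C)(C)C(C)(C)C
F4 | step 7 | methyl (2Z,4R,6E)-4,9-bis[(tert-butyldimethylsilyl)oxy]-3,7-dimethylnona-2,6-dienoate | COC(=O)/C=C(/C)[C@H](O[Si](C)(C)C(C)(C)C)C/C=C(\C)CCO[Si](C)(C)C(C)(C)C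
F5 | step 7 | (2Z,4R,6E)-4,9-bis[(tert-butyldimethylsilyl)oxy]-3,7-dimethylnona-2,6-dien-1-ol | OC/C=C(/C)[C@H](O[Si](C)(C)C(C)(C)C)C/C=C(\C)CCO[Si](C)(C)C(C)(C)C
F6 | step 7 | (2Z,4R,6E)-4,9-bis[(tert-butyldimethylsilyl)oxy]-3,7-dimethylnona-2,6-dienal | O=C/C=C(/C)[C@H](O[Si](C)(C)C(C)(C)C)C/C=C(\C)CCO[Si](C)(C)C(C)(C)C
F7 | step 7 | methyl (4R,5Z,7R,9E)-7,12-bis[(tert-butyldimethylsilyl)oxy]-4-hydroxy-6,10-dimethyldodeca-5,9-dien-2-ynoate | COC(=O)C#C[C@H](O)/C=C(/C)[C@H](O[Si](C)(C)C(C)(C)C)C/C=C(\C)CCO[Si](C)(C)C(C)(C)C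
F8 | step 7 | (5R)-5-[(1Z,3R,5E)-3,8-bis[(tert-butyldimethylsilyl)oxy]-2,6-dimethylocta-1,5-dien-1-yl]-3-(hydroxymethyl)furan-2(5H)-one | O=C1O[C@@H](C=C1CO)/C=C(/C)[C@H](O[Si](C)(C)C(C)(C)C)C/C=C(\C)CCO[Si](C)(C)C(C)(C)C
F9 | step 13 | (3R,6R,7S)-3-[(tert-butyldimethylsilyl)oxy]-8-oxogermacra-1(10)E,4Z,11(13)-trien-12,6-olide | C=C1C(=O)O[C@@H]2/C=C(/C)[C@H](O[Si](C)(C)C(C)(C)C)C/C=C(\C)CC(=O)[C@@H]12
F10 | step 13 | (3R,6R,7R,8R)-3-[(tert-butyldimethylsilyl)oxy]-8-hydroxygermacra-1(10)E,4Z,11(13)-trien-12,6-olide | C=C1C(=O)O[C@@H]2/C=C(/C)[C@H](O[Si](C)(C)C(C)(C)C)C/C=C(\C)C[C@@H](O)[C@@H]12
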